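**Plan** (prenyl = 3‑methylbut‑2‑en‑1‑yl)

- Retrosynthesis, last ring first: the 2H‑pyran is cut at O–CMe2 and at C3–CH= (formal [3+3] with prenal). This is possible because the pyran O–C=C is the C2‑enol/C3 carbon of a 2‑hydroxycyclohex‑2‑ene‑1,4‑dione (an enolised cyclic 1,3‑diketone), and the other four ring atoms plus the gem‑dimethyl group are the chain of prenal.
- Next the acylal C–O(acyl) bond is cut (retro‑oxa‑Michael) to a hydroxyquinone acid, which comes from a resorcinol ring by Teuber oxidation. The cage is opened by retro‑Diels–Alder/retro‑Claisen to a catechol bis(1,1‑dimethylallyl) ether, and the diaryl ether is cut (Ullmann) into a prenylated phloroglucinol bis‑MOM ether and a 2‑bromogallate.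
- Forward ring order: temporary benzodioxole (orthoformate) → cyclohexadienone → bicyclo[2.2.2]octene + tetrahydrofuran in one Claisen/Diels–Alder cascade → spiro 1,3‑dioxin‑4‑one with dearomatisation of the carbocycle → 2H‑pyran last.
- Stereochemistry: the four cage centres are fixed relative to each other by the geometry of the intramolecular [4+2]. The absolute configuration comes from a (−)‑menthyloxymethyl acetal (a MOM surrogate from the chiral pool) that makes the two cage antipodes diastereomers, separated once after the cascade. The spiro carbon and the CH(prenyl) carbon are set by reversible conjugate addition/ketonisation and can re‑equilibrate in the last step.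

Key step: step 13

Remark: the natural configuration at the spiro acylal carbon (S) and at the adjacent CH(prenyl) carbon (S) is assumed to be the thermodynamically preferred one, both centres being equilibratable (retro‑oxa‑Michael/oxa‑Michael and enolisation).
Remark: tert‑butyl (2‑methylbut‑3‑en‑2‑yl) carbonate is taken as a purchasable reagent (otherwise it is one step from 2‑methylbut‑3‑en‑2‑ol and Boc2O).
Cage locants used in names (4‑oxatricyclo[4.3.1.0(3,7)]dec‑8‑en‑2‑one): C1 = oxygenated bridgehead next to the ketone C2; C3 = prenyl‑bearing carbon; O4; C5 = CMe2; C6 = CH; C7 = bridgehead carrying the ether oxygen; C8=C9 alkene with the carboxyl on C8; C10 = CH2.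

**Route**

Step 1
Reactants: 1 phloroglucinol
Product: 2 3,5‑bis(methoxymethoxy)phenol
Conditions: MOMCl (2.1 equiv), i‑Pr2NEt, DMF, 0 °C → rt; chromatography
Reagents that add atoms: chloromethyl methyl ether COCCl
Why: Statistical double O‑alkylation of the C3‑symmetric triphenol (MOM acetal formation) should give the bis‑ether after separation from mono‑ and tris‑ethers, which can be recycled; no stereocentre is formed.

Step 2
Reactants: 2 3,5‑bis(methoxymethoxy)phenol
Product: 3 3,5‑bis(methoxymethoxy)‑2‑prenylphenol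
Conditions: NaH, toluene, 0 °C; prenyl bromide, rt
Reagents that add atoms: prenyl bromide CC(C)=CCBr
Why: In a non‑polar solvent the tightly ion‑paired sodium phenoxide should undergo ortho C‑alkylation (phenoxide C‑prenylation), the two ortho positions being equivalent, which places prenyl between the free OH and one OMOM group; no stereocentre is formed.

Step 3
Reactants: 4 methyl gallate
Product: 5 methyl 2‑ethoxy‑7‑hydroxy‑1,3‑benzodioxole‑5‑carboxylate
Conditions: HC(OEt)3, Amberlyst‑15 (cat.), toluene, reflux (EtOH distilled off)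
Reagents that add atoms: triethyl orthoformate CCOC(OCC)OCC
Why: Acid‑catalysed transorthoesterification ties two adjacent phenols of the symmetric triol into a cyclic orthoformate (catechol protection) and leaves one OH free; the orthoester carbon forms as a racemate and is removed in step 7.

Step 4
Reactants: 5 methyl 2‑ethoxy‑7‑hydroxy‑1,3‑benzodioxole‑5‑carboxylate
Product: 6 methyl 2‑ethoxy‑7‑{[(1R,2S,5R)‑menthyloxy]methoxy}‑1,3‑benzodioxole‑5‑carboxylate
Conditions: (−)‑menthyl chloromethyl ether, i‑Pr2NEt, CH2Cl2, 0 °C → rt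
Reagents that add atoms: (−)‑menthyl chloromethyl ether ClCO[C@@H]1C[C@H](C)CC[C@H]1C(C)C
Why: O‑alkylation of the remaining phenol with the chiral chloromethyl ether (MOM‑type acetal formation) installs an acid‑labile group that also carries the resolving element; the menthyl stereocentres come from the chiral pool and are not touched.

Step 5
Reactants: 6 methyl 2‑ethoxy‑7‑{[(1R,2S,5R)‑menthyloxy]methoxy}‑1,3‑benzodioxole‑5‑carboxylate
Product: 7 methyl 4‑bromo‑2‑ethoxy‑7‑{[(1R,2S,5R)‑menthyloxy]methoxy}‑1,3‑benzodioxole‑5‑carboxylate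
Conditions: NBS, NaHCO3, MeCN, 0 °C → rt, dark
Reagents that add atoms: N‑bromosuccinimide O=C1CCC(=O)N1Br
Why: Electrophilic aromatic bromination should occur para to the acetal‑protected alkoxy group and ortho to the dioxole oxygen, the usual site for 5‑alkoxy‑3,4‑dioxygenated benzoates, and buffered NBS spares the orthoester.

Step 6
Reactants: 3 3,5‑bis(methoxymethoxy)‑2‑prenylphenol; 7 methyl 4‑bromo‑2‑ethoxy‑7‑{[(1R,2S,5R)‑menthyloxy]methoxy}‑1,3‑benzodioxole‑5‑carboxylate
Product: 8 methyl 4‑[3,5‑bis(methoxymethoxy)‑2‑prenylphenoxy]‑2‑ethoxy‑7‑{[(1R,2S,5R)‑menthyloxy]methoxy}‑1,3‑benzodioxole‑5‑carboxylate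
Conditions: CuI (cat.), picolinic acid (cat.), K3PO4, DMSO, 90 °C
Reagents that add atoms: none
Why: Copper‑catalysed Ullmann diaryl ether synthesis, in which the ortho ester assists the copper and the picolinic acid system is suited to ortho‑substituted partners, while orthoester, acetals and the prenyl group are inert to the basic medium.

Step 7
Reactants: 8 methyl 4‑[3,5‑bis(methoxymethoxy)‑2‑prenylphenoxy]‑2‑ethoxy‑7‑{[(1R,2S,5R)‑menthyloxy]methoxy}‑1,3‑benzodioxole‑5‑carboxylate
Product: 9 methyl 2‑[3,5‑bis(methoxymethoxy)‑2‑prenylphenoxy]‑3,4‑dihydroxy‑5‑{[(1R,2S,5R)‑menthyloxy]methoxy}benzoate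
Conditions: PPTS (cat.), MeOH/THF, rt
Reagents that add atoms: none
Why: Mild acid‑catalysed transorthoesterification to methanol releases the catechol, because cyclic aryl orthoformates exchange far faster than aryl MOM‑type acetals, so the three acetal ethers should survive.

Step 8
Reactants: 9 methyl 2‑[3,5‑bis(methoxymethoxy)‑2‑prenylphenoxy]‑3,4‑dihydroxy‑5‑{[(1R,2S,5R)‑menthyloxy]methoxy}benzoate
Product: 10 methyl 2‑[3,5‑bis(methoxymethoxy)‑2‑prenylphenoxy]‑3,4‑bis[(2‑methylbut‑3‑en‑2‑yl)oxy]‑5‑{[(1R,2S,5R)‑menthyloxy]methoxy}benzoate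
Conditions: Pd(PPh3)4 (cat.), tert‑butyl (2‑methylbut‑3‑en‑2‑yl) carbonate (excess), THF, 0 °C → rt
Reagents that add atoms: tert‑butyl (2‑methylbut‑3‑en‑2‑yl) carbonate C=CC(C)(C)OC(=O)OC(C)(C)C
Why: Pd(0)‑catalysed decarboxylative O‑allylation (Tsuji–Trost) of both catechol hydroxyls at the more substituted terminus of the 1,1‑dimethyl‑π‑allyl complex gives the bis(1,1‑dimethylallyl) ether at low temperature, the standard entry to caged Garcinia xanthone precursors.

Step 9
Reactants: 10 methyl 2‑[3,5‑bis(methoxymethoxy)‑2‑prenylphenoxy]‑3,4‑bis[(2‑methylbut‑3‑en‑2‑yl)oxy]‑5‑{[(1R,2S,5R)‑menthyloxy]methoxy}benzoate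
Product: 12 caged ester methyl (1R,3R,6S,7S)‑7‑[3,5‑bis(methoxymethoxy)‑2‑prenylphenoxy]‑1‑{[(1R,2S,5R)‑menthyloxy]methoxy}‑5,5‑dimethyl‑2‑oxo‑3‑prenyl‑4‑oxatricyclo[4.3.1.0(3,7)]dec‑8‑ene‑8‑carboxylate, via Claisen dienone 11 (not isolated)
Conditions: DMF, 120 °C; chromatographic separation of the two cage diastereomers
Reagents that add atoms: none
Why: Aromatic Claisen rearrangement of the allyl ether para to the ester onto the neighbouring O‑allylated carbon gives dienone 11, whose diene is trapped by intramolecular Diels–Alder reaction with the remaining 1,1‑dimethylallyl ether (Claisen/Diels–Alder cascade); the tether fixes the relative configuration of the four cage centres, both cage antipodes are expected in comparable amounts, and as menthyl‑acetal diastereomers they are to be separated to give the (1R,3R,6S,7S) cage.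

Step 10
Reactants: 12 caged ester (bis‑MOM ether and menthyloxymethyl ether)
Product: 13 methyl (1R,3R,6S,7S)‑7‑(3,5‑dihydroxy‑2‑prenylphenoxy)‑1‑hydroxy‑5,5‑dimethyl‑2‑oxo‑3‑prenyl‑4‑oxatricyclo[4.3.1.0(3,7)]dec‑8‑ene‑8‑carboxylate
Conditions: HCl (1.25 M in MeOH), 0 °C → rt, monitored
Reagents that add atoms: none
Why: Acid‑catalysed acetal exchange with methanol (MOM‑type deprotection) should remove the two aryl MOM groups and the tertiary menthyloxymethyl ether, and low temperature with short contact should prevent chroman formation from the ortho‑prenylphenol; no stereocentre is affected.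

Step 11
Reactants: 13 caged triol methyl ester
Product: 14 (1R,3R,6S,7S)‑7‑(3,5‑dihydroxy‑2‑prenylphenoxy)‑1‑hydroxy‑5,5‑dimethyl‑2‑oxo‑3‑prenyl‑4‑oxatricyclo[4.3.1.0(3,7)]dec‑8‑ene‑8‑carboxylic acid
Conditions: Me3SnOH, 1,2‑dichloroethane, 70 °C; aq. HCl work‑up
Reagents that add atoms: trimethyltin hydroxide C[Sn](C)(C)O
Why: Trimethyltin hydroxide hydrolyses methyl esters under essentially neutral conditions, which should avoid conjugate addition to the cage enoate and base‑induced changes at the bridgehead α‑ketol.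

Step 12
Reactants: 14 caged triol acid
Product: 16 spiro acylal in which the C8 carboxyl oxygen and the C7 ether oxygen of the cage are both bound to C6′ (S) of a (5′S)‑2′‑hydroxy‑5′‑prenylcyclohex‑2′‑ene‑1′,4′‑dione ring, via hydroxyquinone acid 15 (not isolated)
Conditions: (KSO3)2NO, KH2PO4 buffer, acetone/H2O, 0 °C → rt; then pH 2, extraction, CSA (cat.), CH2Cl2, rt
Reagents that add atoms: potassium nitrosodisulfonate (Fremy's salt) [K+].[K+].[O]N(S(=O)(=O)[O-])S(=O)(=O)[O-]
Why: Proposed new method: Teuber oxidation (known) converts the resorcinol ring at its only free position para to a hydroxyl into the 2‑hydroxy‑1,4‑benzoquinone 15, in which the carbon bearing the cage ether oxygen is the β‑carbon of a vinylogous ester held in a 1,5‑relationship to the cage carboxylic acid; acid‑catalysed 6‑exo‑trig conjugate addition of the CO2H group (a ring–chain tautomerism like 2‑acylbenzoic acid → 3‑hydroxyphthalide) followed by ketonisation at the prenyl‑bearing carbon should give the spiro acylal, the closest known type being intramolecular oxa‑Michael lactonisation of carboxylic acids onto enones and quinones; since addition and ketonisation are reversible, the spiro carbon (planar C=O flank on the side of the cage CH bridge C6) and the CH(prenyl) carbon (prenyl trans to the cage ether oxygen) are expected under thermodynamic control.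

Step 13
Reactants: 16 spiro hydroxy‑enedione; 17 prenal (3‑methylbut‑2‑enal)
Product: 19 CNP0222516.1, via 1‑oxatriene 18 (not isolated)
Conditions: prenal (excess), ethylenediammonium diacetate (cat.), CH2Cl2, rt → 40 °C
Reagents that add atoms: none
Why: The buffered diamine turns prenal into its iminium ion, which is attacked by the enol carbon C3′ of the 2‑hydroxycyclohex‑2‑ene‑1,4‑dione (Knoevenagel condensation), and loss of the amine gives the 1‑oxatriene 18, which closes by thermal disrotatory oxa‑6π electrocyclisation. The closest known reaction type is the formal [3+3] annulation of 2‑hydroxy‑1,4‑quinones and cyclic 1,3‑diones with enals (lawsone with prenal gives dehydro‑α‑lapachone). The one ring closed is the 2,2‑dimethyl‑2H‑pyran, by intermolecular C–C bond formation followed by 6π‑electrocyclic O–C bond formation. No new stereocentre arises, since the CMe2 carbon is not stereogenic and the cage is untouched, while the enolisable CH(prenyl) centre can settle under the amine/acid buffer into the more stable arrangement, so that epimeric material from step 12 should converge. Site selectivity (enol carbon against the α‑CH of the C4′ ketone) follows from the far higher nucleophilicity of the vinylogous acid, and the linear pyran (oxygen on C2′, 1,4‑dione retained) is favoured over the angular one because the reversible electrocyclisation avoids a vicinal dione. The aprotic solvent and the catalytic, buffered amine are chosen to spare the cage enoate and the acylal.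

**Compound list**

1 | phloroglucinol (benzene‑1,3,5‑triol) | Oc1cc(O)cc(O)c1 | starting material
2 | 3,5‑bis(methoxymethoxy)phenol | COCOc1cc(O)cc(OCOC)c1 | intermediate
3 | 3,5‑bis(methoxymethoxy)‑2‑(3‑methylbut‑2‑en‑1‑yl)phenol | Oc1cc(OCOC)cc(OCOC)c1CC=C(C)C | intermediate
4 | methyl gallate (methyl 3,4,5‑trihydroxybenzoate) | COC(=O)c1cc(O)c(O)c(O)c1 | starting material
5 | methyl 2‑ethoxy‑7‑hydroxy‑1,3‑benzodioxole‑5‑carboxylate (racemic at the orthoester carbon) | CCOC1Oc2cc(C(=O)OC)cc(O)c2O1 | intermediate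
6 | methyl 2‑ethoxy‑7‑({[(1R,2S,5R)‑5‑methyl‑2‑(propan‑2‑yl)cyclohexyl]oxy}methoxy)‑1,3‑benzodioxole‑5‑carboxylate (both epimers at the orthoester carbon) | CCOC1Oc2cc(C(=O)OC)cc(OCO[C@@H]3C[C@H](C)CC[C@H]3C(C)C)c2O1 | intermediate
7 | methyl 4‑bromo‑2‑ethoxy‑7‑({[(1R,2S,5R)‑menthyl]oxy}methoxy)‑1,3‑benzodioxole‑5‑carboxylate (both epimers at the orthoester carbon) | CCOC1Oc2c(Br)c(C(=O)OC)cc(OCO[C@@H]3C[C@H](C)CC[C@H]3C(C)C)c2O1 | intermediate
8 | methyl 4‑[3,5‑bis(methoxymethoxy)‑2‑prenylphenoxy]‑2‑ethoxy‑7‑({[(1R,2S,5R)‑menthyl]oxy}methoxy)‑1,3‑benzodioxole‑5‑carboxylate (both epimers at the orthoester carbon) | CCOC1Oc2c(Oc3cc(OCOC)cc(OCOC)c3CC=C(C)C)c(C(=O)OC)cc(OCO[C@@H]4C[C@H](C)CC[C@H]4C(C)C)c2O1 | intermediate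
9 | methyl 2‑[3,5‑bis(methoxymethoxy)‑2‑prenylphenoxy]‑3,4‑dihydroxy‑5‑({[(1R,2S,5R)‑menthyl]oxy}methoxy)benzoate | COC(=O)c1cc(OCO[C@@H]2C[C@H](C)CC[C@H]2C(C)C)c(O)c(O)c1Oc1cc(OCOC)cc(OCOC)c1CC=C(C)C | intermediate
10 | methyl 2‑[3,5‑bis(methoxymethoxy)‑2‑prenylphenoxy]‑3,4‑bis[(2‑methylbut‑3‑en‑2‑yl)oxy]‑5‑({[(1R,2S,5R)‑menthyl]oxy}methoxy)benzoate | COC(=O)c1cc(OCO[C@@H]2C[C@H](C)CC[C@H]2C(C)C)c(OC(C)(C)C=C)c(OC(C)(C)C=C)c1Oc1cc(OCOC)cc(OCOC)c1CC=C(C)C | intermediate
11 | Claisen dienone (not isolated): methyl (5R)‑6‑aryloxy‑3‑(menthyloxymethoxy)‑5‑[(2‑methylbut‑3‑en‑2‑yl)oxy]‑4‑oxo‑5‑prenylcyclohexa‑2,6‑diene‑1‑carboxylate‑type 2,4‑cyclohexadienone, aryl = 3,5‑bis(methoxymethoxy)‑2‑prenylphenyl | C=CC(C)(C)O[C@@]1(CC=C(C)C)C(=O)C(OCO[C@@H]2C[C@H](C)CC[C@H]2C(C)C)=CC(C(=O)OC)=C1Oc1cc(OCOC)cc(OCOC)c1CC=C(C)C | intermediate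
12 | caged ester, methyl (1R,3R,6S,7S)‑7‑[3,5‑bis(methoxymethoxy)‑2‑prenylphenoxy]‑1‑({[(1R,2S,5R)‑menthyl]oxy}methoxy)‑5,5‑dimethyl‑2‑oxo‑3‑prenyl‑4‑oxatricyclo[4.3.1.0(3,7)]dec‑8‑ene‑8‑carboxylate | COC(=O)C1=C[C@]3(OCO[C@@H]2C[C@H](C)CC[C@H]2C(C)C)C[C@H]4C(C)(C)O[C@@](CC=C(C)C)(C3=O)[C@@]14Oc1cc(OCOC)cc(OCOC)c1CC=C(C)C | intermediate
13 | methyl (1R,3R,6S,7S)‑7‑(3,5‑dihydroxy‑2‑prenylphenoxy)‑1‑hydroxy‑5,5‑dimethyl‑2‑oxo‑3‑prenyl‑4‑oxatricyclo[4.3.1.0(3,7)]dec‑8‑ene‑8‑carboxylate | COC(=O)C1=C[C@]3(O)C[C@H]4C(C)(C)O[C@@](CC=C(C)C)(C3=O)[C@@]14Oc1cc(O)cc(O)c1CC=C(C)C | intermediate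
14 | (1R,3R,6S,7S)‑7‑(3,5‑dihydroxy‑2‑prenylphenoxy)‑1‑hydroxy‑5,5‑dimethyl‑2‑oxo‑3‑prenyl‑4‑oxatricyclo[4.3.1.0(3,7)]dec‑8‑ene‑8‑carboxylic acid | OC(=O)C1=C[C@]3(O)C[C@H]4C(C)(C)O[C@@](CC=C(C)C)(C3=O)[C@@]14Oc1cc(O)cc(O)c1CC=C(C)C | intermediate
15 | hydroxyquinone acid (not isolated): (1R,3R,6S,7S)‑1‑hydroxy‑7‑[(5‑hydroxy‑3,6‑dioxo‑2‑prenylcyclohexa‑1,4‑dien‑1‑yl)oxy]‑5,5‑dimethyl‑2‑oxo‑3‑prenyl‑4‑oxatricyclo[4.3.1.0(3,7)]dec‑8‑ene‑8‑carboxylic acid | OC(=O)C1=C[C@]3(O)C[C@H]4C(C)(C)O[C@@](CC=C(C)C)(C3=O)[C@@]14OC1=C(CC=C(C)C)C(=O)C=C(O)C1=O | intermediate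
16 | spiro acylal: (5′S,6′S)‑2′‑hydroxy‑5′‑prenylcyclohex‑2′‑ene‑1′,4′‑dione whose C6′ is bound to the C8 carboxyl oxygen and the C7 ether oxygen of the (1R,3R,6S,7S) cage (spiro 1,3‑dioxin‑4‑one) | CC(C)=CC[C@H]1C(=O)C=C(O)C(=O)[C@@]12OC(=O)C1=C[C@]3(O)C[C@H]4C(C)(C)O[C@@](CC=C(C)C)(C3=O)[C@@]14O2 | intermediate
17 | prenal (3‑methylbut‑2‑enal) | CC(C)=CC=O | starting material
18 | 1‑oxatriene (not isolated): 3′‑(3‑methylbut‑2‑enylidene)cyclohexane‑1′,2′,4′‑trione form of 16, diene chain syn to the C2′ carbonyl | CC(C)=CC[C@H]1C(=O)/C(=C/C=C(C)C)C(=O)C(=O)[C@@]12OC(=O)C1=C[C@]3(O)C[C@H]4C(C)(C)O[C@@](CC=C(C)C)(C3=O)[C@@]14O2 | intermediate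
19 | CNP0222516.1: 16 with a 2,2‑dimethyl‑2H‑pyran fused through O–C2′ and C3′ | CC(C)=CC[C@H]1C(=O)C2=C(OC(C)(C)C=C2)C(=O)[C@@]12OC(=O)C1=C[C@]3(O)C[C@H]4C(C)(C)O[C@@](CC=C(C)C)(C3=O)[C@@]14O2 | target

**Count**

Total steps: 13. Longest linear sequence: 11 steps (methyl gallate 4 → 19, steps 3–13).

**Steps most likely to fail**

1. Step 12 (Proposed new method). What may go wrong: the ring–chain equilibrium may rest on the side of the open hydroxyquinone acid, so that no net conjugate addition occurs, or the acylal may close with the wrong spiro configuration and fail to equilibrate. The fallback uses known chemistry and closes the ring under kinetic control. It sets out from 15, isolated this time after the Teuber oxidation and acidification. Sodium dithionite (EtOAc/H2O) reduces it to the hydroxyhydroquinone acid F1. Acetic anhydride (2 equiv) with pyridine at low temperature should acylate the two unhindered phenols and spare the one flanked by two oxygen substituents, giving the diacetate F2. PhI(OAc)2 in hexafluoroisopropanol/CH2Cl2 at 0 °C then oxidises the remaining phenol. The phenoxonium ion is best stabilised at the ortho carbon bearing the cage ether oxygen and is captured there by the carboxylic acid (hypervalent‑iodine dearomative ortho‑spirolactonisation of a 2‑alkoxyphenol), giving the spirodienone bis(enol acetate) F3. Mild methanolysis (K2CO3, MeOH, 0 °C) removes both enol acetates, and ketonisation at the prenyl‑bearing carbon brings the route back at 16.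

2. Step 13. What may go wrong: amine‑induced retro‑oxa‑Michael opening of the acylal, aza‑Michael addition to the cage enoate, or closure through the C4′ carbonyl oxygen to the angular pyran. The fallback sets out from 16 and avoids any amine. C‑Prenylation of the lithium salt of the vinylogous acid (LiH, prenyl bromide, DMSO, rt; the lapachol‑type alkylation) gives the C‑prenyl hydroxy‑enedione F4. DDQ (CH2Cl2, rt) then abstracts hydride from the doubly activated allylic CH2, and the resulting 1‑oxatriene closes by the same oxa‑6π electrocyclisation (the lapachol → dehydro‑α‑lapachone oxidation), returning at 19.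

3. Step 9. What may go wrong: poor chromatographic discrimination of the two menthyl‑acetal diastereomers (no facial bias is expected from the remote auxiliary), or erosion of the site selectivity of the first Claisen shift. The fallback sets out from 10 and replaces the diastereomer separation by a classical resolution. The unseparated mixture of 12 and its cage‑antipodal diastereomer F5 is carried through steps 10 and 11. Loss of the menthyl acetal turns the diastereomers into enantiomers, so the triol ester is obtained together with its antipode F6, and the acid 14 together with its antipode F7. The racemic acid is resolved by fractional crystallisation of its salt with 1‑phenylethylamine (whichever enantiomer gives the less soluble salt of the wanted acid), salt F8, and acidification returns the route at enantiopure 14.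

**Further compounds**

F1 | step 12 | (1R,3R,6S,7S)‑1‑hydroxy‑5,5‑dimethyl‑2‑oxo‑3‑prenyl‑7‑(3,5,6‑trihydroxy‑2‑prenylphenoxy)‑4‑oxatricyclo[4.3.1.0(3,7)]dec‑8‑ene‑8‑carboxylic acid | OC(=O)C1=C[C@]3(O)C[C@H]4C(C)(C)O[C@@](CC=C(C)C)(C3=O)[C@@]14Oc1c(CC=C(C)C)c(O)cc(O)c1O
F2 | step 12 | (1R,3R,6S,7S)‑7‑(3,5‑diacetoxy‑6‑hydroxy‑2‑prenylphenoxy)‑1‑hydroxy‑5,5‑dimethyl‑2‑oxo‑3‑prenyl‑4‑oxatricyclo[4.3.1.0(3,7)]dec‑8‑ene‑8‑carboxylic acid | OC(=O)C1=C[C@]3(O)C[C@H]4C(C)(C)O[C@@](CC=C(C)C)(C3=O)[C@@]14Oc1c(CC=C(C)C)c(OC(C)=O)cc(OC(C)=O)c1O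
F3 | step 12 | spirodienone bis(enol acetate): 3′,5′‑diacetoxy‑2′‑prenylcyclohexa‑2′,4′‑dien‑6′‑one spiro‑fused at C1′ (S) to the cage 1,3‑dioxin‑4‑one | CC(C)=CCC1=C(OC(C)=O)C=C(OC(C)=O)C(=O)[C@@]12OC(=O)C1=C[C@]3(O)C[C@H]4C(C)(C)O[C@@](CC=C(C)C)(C3=O)[C@@]14O2
F4 | step 13 | C3′‑prenyl derivative of 16 (2′‑hydroxy‑3′,5′‑diprenylcyclohex‑2′‑ene‑1′,4′‑dione spiro acylal) | CC(C)=CC[C@H]1C(=O)C(CC=C(C)C)=C(O)C(=O)[C@@]12OC(=O)C1=C[C@]3(O)C[C@H]4C(C)(C)O[C@@](CC=C(C)C)(C3=O)[C@@]14O2
F5 | step 9 | cage‑antipodal diastereomer of 12, (1S,3S,6R,7R) cage with (1R,2S,5R)‑menthyl | COC(=O)C1=C[C@@]3(OCO[C@@H]2C[C@H](C)CC[C@H]2C(C)C)C[C@@H]4C(C)(C)O[C@](CC=C(C)C)(C3=O)[C@]14Oc1cc(OCOC)cc(OCOC)c1CC=C(C)C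
F6 | step 9 | enantiomer of 13, (1S,3S,6R,7R) | COC(=O)C1=C[C@@]3(O)C[C@@H]4C(C)(C)O[C@](CC=C(C)C)(C3=O)[C@]14Oc1cc(O)cc(O)c1CC=C(C)C
F7 | step 9 | enantiomer of 14, (1S,3S,6R,7R) | OC(=O)C1=C[C@@]3(O)C[C@@H]4C(C)(C)O[C@](CC=C(C)C)(C3=O)[C@]14Oc1cc(O)cc(O)c1CC=C(C)C
F8 | step 9 | 1‑phenylethylammonium salt of 14 (amine drawn without its configuration) | [O-]C(=O)C1=C[C@]3(O)C[C@H]4C(C)(C)O[C@@](CC=C(C)C)(C3=O)[C@@]14Oc1cc(O)cc(O)c1CC=C(C)C.CC([NH3+])c1ccccc1
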